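**Retrosynthetic overview**
- C40 is cut at C11′=C12′ (Wittig) into a ring-A C25 ynal and a ring-B C15 acetylenic ylide; the 7E double bond is made last by hydroxyl-directed reduction of a 7,8-triple bond.
- Key disconnection C6–C7: a C16 polyenynal, masked in the flask and lithiated at its alkyne terminus (a reversed-polarity, extended homoenolate-type donor), adds to the ketone of (R)-phorenol; C6 is set relative to C3, which is then inverted (Mitsunobu).
- The C16 ynal comes from C10-dialdehyde and a C6 enynyl ylide; the ring-B C15 unit comes from an enol triflate (reductive triflation of (S)-phorenol silyl ether) and the same C6 enynol (Sonogashira).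
- No ring is built: both rings are the carbocycle of ketoisophorone, reduced enantiodivergently; ring A is joined to the chain first, ring B last.

Assumption: locants follow carotenoid usage with the 3,6-dihydroxy-ε ring unprimed (C1–C15) and the acetylenic ring primed; the target SMILES is read as 3S,6R (3,6-cis-diol), 3′R, all-E. The facial sense of step 4 is predicted from a conformational model, not from a reported result.

**Step 1**
Reactants: 1 (2E)-3-methylpent-2-en-4-yn-1-ol
Product: 2 [(2E)-3-methylpent-2-en-4-yn-1-yl]triphenylphosphonium bromide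
Conditions: PPh3·HBr (1.05 equiv), MeOH, rt, 16 h
Reagents that add atoms: triphenylphosphine hydrobromide, [Br-].[PH+](c1ccccc1)(c1ccccc1)c1ccccc1
Why: Phosphonium salt formation by substitution of the protonated primary allylic alcohol by PPh3; the E geometry is kept and the salt is purified by crystallisation.

**Step 2**
Reactants: 2 enynyl phosphonium bromide; 3 (2E,4E,6E)-2,7-dimethylocta-2,4,6-trienedial (C10-dialdehyde)
Product: 5 (2E,4E,6E,8E,10E)-2,7,11-trimethyltrideca-2,4,6,8,10-pentaen-12-ynal, via enynyl ylide 4 (not isolated)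
Conditions: 3 (3 equiv), NaOMe (1.05 equiv), CH2Cl2/MeOH, 0 °C → rt; then heptane, 80 °C
Reagents that add atoms: none
Why: Wittig olefination; the threefold excess of the symmetrical dialdehyde limits reaction to one formyl group, and the Z/E mixture at the new C11=C12 bond converges to E on heating (thermal isomerisation).

**Step 3**
Reactants: 6 2,6,6-trimethylcyclohex-2-ene-1,4-dione (ketoisophorone)
Product: 7 (4R)-4-hydroxy-2,6,6-trimethylcyclohex-2-en-1-one ((R)-phorenol)
Conditions: RuCl[(R,R)-TsDPEN](p-cymene) (0.5 mol %), i-PrOH, rt; crystallise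
Reagents that add atoms: none
Why: Noyori asymmetric transfer hydrogenation reduces only the unhindered C4 carbonyl; the C=C takes the role of the aryl group (CH/π), so the (R,R) catalyst is expected to give the 4R alcohol, which becomes C3 of ring A.

**Step 4 (key step)**
Reactants: 5 C16 polyenynal; 7 (R)-phorenol
Product: 11 (3R,6R)-3,6-dihydroxy-7,8-didehydro-12′-apo-ε-caroten-12′-al (3,6-trans-diol), via lithium amino-alkoxide 8 (not isolated), via dilithio acetylide 9 (not isolated), via lithium phorenolate 10 (not isolated)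
Conditions: 5, LiN(Me)CH2CH2NMe2 (1.1 equiv, from Me2NCH2CH2NHMe + n-BuLi), THF, −78 → −40 °C; LDA (1.2 equiv), −78 °C; then 10 (1.3 equiv, from 7 + LiHMDS, THF, −78 °C), −78 → −20 °C; pH 7 buffer
Reagents that add atoms: none
Why: Proposed new method: in 5 the alkyne terminus (C7 of the target) is the remote acceptor position of the conjugated aldehyde; masking CHO as the lithium α-amino alkoxide 8 removes that acceptor character and allows C–H lithiation to 9, a reversed-polarity (donor) equivalent of this carbon, i.e. an extended homoenolate, which adds 1,2 to the ketone carbon of 10, so two carbons that are both acceptors in the parent carbonyl compounds are joined (closest known reactions: in-situ α-amino-alkoxide protection of aldehydes before lithiation, and alkynyl-dianion additions to 2,6,6-trimethylcyclohexenones in abscisic acid syntheses); C6 is set by axial attack on the half-chair that keeps C3–OLi pseudo-equatorial, anti to the pseudo-axial C1 methyl and therefore cis to O3, giving the 3,6-trans-diol, with the minor cis isomer removed by chromatography.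

**Step 5**
Reactants: 11 C25 trans-diol ynal
Product: 12 3-O-(4-nitrobenzoyl) derivative of the (3S,6R) C25 ynal (3,6-cis)
Conditions: PPh3, DIAD, 4-O2NC6H4CO2H (1.5 equiv each), THF, 0 °C → rt
Reagents that add atoms: 4-nitrobenzoic acid, OC(=O)c1ccc(cc1)[N+](=O)[O-]
Why: Mitsunobu reaction: SN2 inversion at the secondary allylic C3 (3R → 3S) puts O3 cis to the 6-OH; the tertiary propargylic alcohol does not react and the aldehyde is tolerated.

**Step 6**
Reactants: 6 ketoisophorone
Product: 13 (4S)-4-hydroxy-2,6,6-trimethylcyclohex-2-en-1-one ((S)-phorenol)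
Conditions: RuCl[(S,S)-TsDPEN](p-cymene) (0.5 mol %), i-PrOH, rt; crystallise
Reagents that add atoms: none
Why: Noyori asymmetric transfer hydrogenation with the enantiomeric catalyst; this carbinol becomes C3′, whose descriptor changes to R once the ring double bond has moved (CIP priority switch, same geometry).

**Step 7**
Reactants: 13 (S)-phorenol
Product: 14 (4S)-4-[(tert-butyldimethylsilyl)oxy]-2,6,6-trimethylcyclohex-2-en-1-one
Conditions: TBSCl, imidazole, DMF, rt
Reagents that add atoms: tert-butyldimethylsilyl chloride, CC(C)(C)[Si](C)(C)Cl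
Why: Standard silylation of the secondary alcohol, needed to carry it through the hydride and enolate chemistry of step 8.

**Step 8**
Reactants: 14 silyl ether
Product: 16 (4R)-4-[(tert-butyldimethylsilyl)oxy]-2,6,6-trimethylcyclohex-1-en-1-yl trifluoromethanesulfonate, via lithium enolate 15 (not isolated)
Conditions: L-Selectride (1.1 equiv), THF, −78 °C; then PhNTf2 (1.2 equiv), −78 °C → rt
Reagents that add atoms: N-phenylbis(trifluoromethanesulfonimide), O=S(=O)(N(c1ccccc1)S(=O)(=O)C(F)(F)F)C(F)(F)F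
Why: Conjugate hydride reduction of the β-unsubstituted, carbonyl-hindered enone gives the tetrasubstituted enolate regiospecifically, and O-triflation traps it (reductive triflation); the stereocentre is untouched.

**Step 9**
Reactants: 16 enol triflate; 1 (2E)-3-methylpent-2-en-4-yn-1-ol
Product: 17 (2E)-5-[(4R)-4-[(tert-butyldimethylsilyl)oxy]-2,6,6-trimethylcyclohex-1-en-1-yl]-3-methylpent-2-en-4-yn-1-ol
Conditions: 1 (1.3 equiv), Pd(PPh3)4 (5 mol %), CuI (10 mol %), i-Pr2NH, DMF, rt
Reagents that add atoms: none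
Why: Sonogashira coupling of the hindered cyclohexenyl triflate with the terminal enyne forms C6′–C7′; the free allylic alcohol is tolerated.

**Step 10**
Reactants: 17 ring-B C15 alcohol
Product: 18 [(2E)-5-[(4R)-4-hydroxy-2,6,6-trimethylcyclohex-1-en-1-yl]-3-methylpent-2-en-4-yn-1-yl]triphenylphosphonium bromide
Conditions: PPh3·HBr (1.3 equiv), MeOH, rt, 16 h
Reagents that add atoms: triphenylphosphine hydrobromide, [Br-].[PH+](c1ccccc1)(c1ccccc1)c1ccccc1
Why: Phosphonium salt formation at the primary allylic position; the excess HBr in methanol cleaves the silyl ether in the same pot, giving the hydroxy C15 Wittig salt.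

**Step 11**
Reactants: 18 ring-B phosphonium bromide; 12 C25 ynal nitrobenzoate
Product: 21 (3S,6R,3′R)-7,8,7′,8′-tetradehydro-ε,β-carotene-3,6,3′-triol, via C15 ylide 19 (not isolated), via C40 nitrobenzoate 20 (not isolated)
Conditions: NaOMe (1.1 equiv), CH2Cl2/MeOH, 0 °C → rt; then NaOMe (1 equiv), MeOH, rt; then EtOAc/heptane, 80 °C
Reagents that add atoms: none
Why: Wittig olefination forms C11′=C12′ (free hydroxyls tolerated), methoxide then removes the activated 4-nitrobenzoate by transesterification, and heating converts the hindered 11′Z isomer to E.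

**Step 12**
Reactants: 21 C40 tetradehydro triol
Product: 22 (3R,3′S,6′R)-7,8-didehydro-β,ε-carotene-3,3′,6′-triol (target; 3S,6R,3′R in the numbering used here)
Conditions: Red-Al (6 equiv), THF, 0 °C → rt; aq. Rochelle salt
Reagents that add atoms: none
Why: Alkoxide-directed trans-hydroalumination of the propargylic alcohol and protonolysis give the 7E alkene; the 7′,8′ triple bond has no propargylic oxygen and is not reduced.

**Compound list**
1 | (2E)-3-methylpent-2-en-4-yn-1-ol | C#C/C(C)=C/CO | starting material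
2 | [(2E)-3-methylpent-2-en-4-yn-1-yl]triphenylphosphonium bromide | C#C/C(C)=C/C[P+](c1ccccc1)(c1ccccc1)c1ccccc1.[Br-] | intermediate
3 | (2E,4E,6E)-2,7-dimethylocta-2,4,6-trienedial | O=C/C(C)=C/C=C/C=C(C)/C=O | starting material
4 | ylide of 2 (not isolated) | [CH-](/C=C(\C)C#C)[P+](c1ccccc1)(c1ccccc1)c1ccccc1 | intermediate
5 | (2E,4E,6E,8E,10E)-2,7,11-trimethyltrideca-2,4,6,8,10-pentaen-12-ynal | C#C/C(C)=C/C=C/C(C)=C/C=C/C=C(C)/C=O | intermediate
6 | 2,6,6-trimethylcyclohex-2-ene-1,4-dione (ketoisophorone) | CC1=CC(=O)CC(C)(C)C1=O | starting material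
7 | (4R)-4-hydroxy-2,6,6-trimethylcyclohex-2-en-1-one | CC1=C[C@H](O)CC(C)(C)C1=O | intermediate
8 | lithium α-amino alkoxide of 5 with N,N,N′-trimethylethylenediamine (not isolated; new centre undefined) | [Li+].C#C/C(C)=C/C=C/C(C)=C/C=C/C=C(C)/C([O-])N(C)CCN(C)C | intermediate
9 | alkyne-lithiated 8, dilithium species (not isolated) | [Li+].[Li+].[C-]#C/C(C)=C/C=C/C(C)=C/C=C/C=C(C)/C([O-])N(C)CCN(C)C | intermediate
10 | lithium alkoxide of 7 (not isolated) | [Li+].CC1=C[C@H]([O-])CC(C)(C)C1=O | intermediate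
11 | (2E,4E,6E,8E,10E)-13-[(1R,4R)-1,4-dihydroxy-2,6,6-trimethylcyclohex-2-en-1-yl]-2,7,11-trimethyltrideca-2,4,6,8,10-pentaen-12-ynal (3R,6R; trans-diol) | CC1=C[C@H](O)CC(C)(C)[C@]1(O)C#C/C(C)=C/C=C/C(C)=C/C=C/C=C(C)/C=O | intermediate
12 | (1S,4R)-4-hydroxy-3,5,5-trimethyl-4-[(3E,5E,7E,9E,11E)-3,7,12-trimethyl-13-oxotrideca-3,5,7,9,11-pentaen-1-yn-1-yl]cyclohex-2-en-1-yl 4-nitrobenzoate (3S,6R; cis) | CC1=C[C@@H](OC(=O)c2ccc(cc2)[N+](=O)[O-])CC(C)(C)[C@]1(O)C#C/C(C)=C/C=C/C(C)=C/C=C/C=C(C)/C=O | intermediate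
13 | (4S)-4-hydroxy-2,6,6-trimethylcyclohex-2-en-1-one | CC1=C[C@@H](O)CC(C)(C)C1=O | intermediate
14 | (4S)-4-[(tert-butyldimethylsilyl)oxy]-2,6,6-trimethylcyclohex-2-en-1-one | CC1=C[C@@H](O[Si](C)(C)C(C)(C)C)CC(C)(C)C1=O | intermediate
15 | lithium (4R)-4-[(tert-butyldimethylsilyl)oxy]-2,6,6-trimethylcyclohex-1-en-1-olate (not isolated) | [Li+].[O-]C1=C(C)C[C@@H](O[Si](C)(C)C(C)(C)C)CC1(C)C | intermediate
16 | (4R)-4-[(tert-butyldimethylsilyl)oxy]-2,6,6-trimethylcyclohex-1-en-1-yl trifluoromethanesulfonate | O=S(=O)(OC1=C(C)C[C@@H](O[Si](C)(C)C(C)(C)C)CC1(C)C)C(F)(F)F | intermediate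
17 | (2E)-5-[(4R)-4-[(tert-butyldimethylsilyl)oxy]-2,6,6-trimethylcyclohex-1-en-1-yl]-3-methylpent-2-en-4-yn-1-ol | OC/C=C(\C)C#CC1=C(C)C[C@@H](O[Si](C)(C)C(C)(C)C)CC1(C)C | intermediate
18 | [(2E)-5-[(4R)-4-hydroxy-2,6,6-trimethylcyclohex-1-en-1-yl]-3-methylpent-2-en-4-yn-1-yl]triphenylphosphonium bromide | C(/C=C(\C)C#CC1=C(C)C[C@@H](O)CC1(C)C)[P+](c1ccccc1)(c1ccccc1)c1ccccc1.[Br-] | intermediate
19 | ylide of 18 (not isolated) | [CH-](/C=C(\C)C#CC1=C(C)C[C@@H](O)CC1(C)C)[P+](c1ccccc1)(c1ccccc1)c1ccccc1 | intermediate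
20 | 3-O-(4-nitrobenzoyl) derivative of 21 (not isolated) | CC1=C[C@@H](OC(=O)c2ccc(cc2)[N+](=O)[O-])CC(C)(C)[C@]1(O)C#C/C(C)=C/C=C/C(C)=C/C=C/C=C(C)/C=C/C=C(\C)C#CC1=C(C)C[C@@H](O)CC1(C)C | intermediate
21 | (3S,6R,3′R)-7,8,7′,8′-tetradehydro-ε,β-carotene-3,6,3′-triol | CC1=C[C@@H](O)CC(C)(C)[C@]1(O)C#C/C(C)=C/C=C/C(C)=C/C=C/C=C(C)/C=C/C=C(\C)C#CC1=C(C)C[C@@H](O)CC1(C)C | intermediate
22 | (3R,3′S,6′R)-7,8-didehydro-β,ε-carotene-3,3′,6′-triol | CC1=C[C@@H](O)CC(C)(C)[C@]1(O)/C=C/C(C)=C/C=C/C(C)=C/C=C/C=C(C)/C=C/C=C(\C)C#CC1=C(C)C[C@@H](O)CC1(C)C | target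

**Step count**
Total: 12 steps. Longest linear sequence: 7 steps (6 → 13 → 14 → 16 → 17 → 18 → 21 → 22).

**Three steps most likely to fail**

Step 4. The risks are incomplete masking or lithiation of the polyenal and a modest diastereomer ratio. The fallback sets out from 5 and comes back at 11. 5 is reduced with NaBH4 (MeOH/CH2Cl2, 0 °C) to the ynol F1. LDA (2.2 equiv) gives its alkoxide–acetylide F2, the type of dianion used for abscisic-acid alkynylations. F2 is added to 10 and gives the triol F3. TEMPO/PhI(OAc)2 then oxidises only the primary polyenylic alcohol and returns 11. This costs two more steps, but no aldehyde is present during the organolithium chemistry.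

Step 5. The SN2 displacement at C3 is flanked by the axial C1 methyl, so elimination or SN2′ can compete; the need for the inversion also rests on the facial sense predicted for step 4. The fallback sets out from 13 and comes back at 21. 13 is deprotonated with LiHMDS to its lithium alkoxide F4 and treated with 9 (made from 5 as in step 4). Attack anti to O3 gives the (3S,6R)-cis-diol ynal F5 directly; it is separated from its trans isomer by chromatography. F5 is the minor product if the model of step 4 holds and the major one if the facial sense is the reverse; both components are cheap. F5 is olefinated with 19 under the conditions of step 11 (there is no ester to cleave) and gives 21, so no inversion is needed.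

Step 12. Red-Al on the complete C40 polyene may over-reduce, form an allene by loss of the C6 oxygen, or scramble E/Z geometry. The fallback sets out from 5 and comes back at 22. It runs through F1 and F2 to the triol F3 as in the first fallback. Red-Al at this C25 stage gives the (7E)-triol F6. TEMPO/PhI(OAc)2 gives the aldehyde F7, and Mitsunobu inversion with 4-nitrobenzoic acid gives the ester F8. A Wittig reaction with 19 and methanolysis in the same pot (through the C40 ester F9) gives 22. The last step is then an olefination and no hydride reagent meets the C40 polyene.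

**Further compounds**
F1 | step 4 | (2E,4E,6E,8E,10E)-2,7,11-trimethyltrideca-2,4,6,8,10-pentaen-12-yn-1-ol | C#C/C(C)=C/C=C/C(C)=C/C=C/C=C(C)/CO
F2 | step 4 | dilithium alkoxide–acetylide of F1 | [Li+].[Li+].[C-]#C/C(C)=C/C=C/C(C)=C/C=C/C=C(C)/C[O-]
F3 | step 4 | (1R,4R)-1-[(3E,5E,7E,9E,11E)-13-hydroxy-3,7,12-trimethyltrideca-3,5,7,9,11-pentaen-1-yn-1-yl]-2,6,6-trimethylcyclohex-2-ene-1,4-diol | CC1=C[C@H](O)CC(C)(C)[C@]1(O)C#C/C(C)=C/C=C/C(C)=C/C=C/C=C(C)/CO
F4 | step 5 | lithium alkoxide of 13 | [Li+].CC1=C[C@@H]([O-])CC(C)(C)C1=O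
F5 | step 5 | (3S,6R)-3,6-dihydroxy-7,8-didehydro-12′-apo-ε-caroten-12′-al (cis-diol; 12 without the ester) | CC1=C[C@@H](O)CC(C)(C)[C@]1(O)C#C/C(C)=C/C=C/C(C)=C/C=C/C=C(C)/C=O
F6 | step 12 | (3R,6R)-12′-apo-ε-carotene-3,6,12′-triol (7E; trans-diol) | CC1=C[C@H](O)CC(C)(C)[C@]1(O)/C=C/C(C)=C/C=C/C(C)=C/C=C/C=C(C)/CO
F7 | step 12 | (3R,6R)-3,6-dihydroxy-12′-apo-ε-caroten-12′-al (7E; trans-diol) | CC1=C[C@H](O)CC(C)(C)[C@]1(O)/C=C/C(C)=C/C=C/C(C)=C/C=C/C=C(C)/C=O
F8 | step 12 | 3-O-(4-nitrobenzoyl)-(3S,6R)-3,6-dihydroxy-12′-apo-ε-caroten-12′-al (7E; cis) | CC1=C[C@@H](OC(=O)c2ccc(cc2)[N+](=O)[O-])CC(C)(C)[C@]1(O)/C=C/C(C)=C/C=C/C(C)=C/C=C/C=C(C)/C=O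
F9 | step 12 | 3-O-(4-nitrobenzoyl) derivative of 22 | CC1=C[C@@H](OC(=O)c2ccc(cc2)[N+](=O)[O-])CC(C)(C)[C@]1(O)/C=C/C(C)=C/C=C/C(C)=C/C=C/C=C(C)/C=C/C=C(\C)C#CC1=C(C)C[C@@H](O)CC1(C)C
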